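Everything rests on reading the C4a–C8a carbocycle of the tetrahydrochromone as an epoxyquinol: C8a ketone, C4a=C5 enone, C6 carbinol and C7–C8 epoxide, with all three oxygens on one face, taken from the bromobenzene cis-dihydrodiol. The key step exploits the alternating trans C5–C8 oxygen array and the 1,3-diaxial C5–O/C7–O span of the dioxepine ring. 6,7-Dihydroxy-2-phenethylchromone adds through O7' to C5 of a 2-alkynoyl epoxyquinol. The enolate then closes the 4-pyranone on the ynone, and O6' opens the epoxide at C7. One flask forms three C–O bonds, two rings and two stereocentres. The precursor is monocyclic apart from its epoxide and holds neither ring.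

Key step: step 8

Remark: all carbocyclic intermediates carry the tetrahydrochromone numbering of 16 (C4a, C5–C8, C8a; primed numbers for the aromatic chromone; α = face of the C6 and C8 oxygens, β = face of the C5 and C7 oxygens), and 6 (the whole-cell dihydroxylation product of bromobenzene) and 11 are taken to be catalogue compounds.

Step 1
Reactants: 1 1-(2-hydroxy-4,5-dimethoxyphenyl)ethanone; 2 ethyl 3-phenylpropanoate
Product: 4 6,7-dimethoxy-2-(2-phenylethyl)-4H-chromen-4-one, via 1,3-diketone 3 (not isolated)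
Conditions: NaH (3.5 equiv), THF, reflux; then conc. HCl, MeOH, reflux
Reagents that add atoms: none
Why: Crossed Claisen condensation of the acetophenone dianion with the ester should give the 1,3-diketone, which cyclodehydrates under acid to the 2-alkylchromone; no stereocentre is formed.

Step 2
Reactants: 4 6,7-dimethoxy-2-(2-phenylethyl)-4H-chromen-4-one
Product: 5 6,7-dihydroxy-2-(2-phenylethyl)-4H-chromen-4-one
Conditions: BBr3 (4 equiv), CH2Cl2, −78 °C to rt; then H2O
Reagents that add atoms: none
Why: Lewis-acid cleavage of both aryl methyl ethers with BBr3 should free the catechol, the chromone and the phenethyl chain being inert and no stereocentre being present.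

Step 3
Reactants: 6 (1S,2S)-3-bromocyclohexa-3,5-diene-1,2-diol
Product: 7 (1S,2R,3R,4S)-3,6-dibromocyclohex-5-ene-1,2,4-triol (C8a-OH, C8-OH and C6-OH α, C7-Br β)
Conditions: NBS (1.05 equiv), THF–H2O 4:1, 0 °C, dark
Reagents that add atoms: N-bromosuccinimide, O=C1CCC(=O)N1Br; water, O
Why: Bromohydrin formation, in which the bromonium ion should form on the unhalogenated, more electron-rich C6=C7 alkene on the β face (anti to the C8 hydroxyl) and water should open it at the allylic C6 from the α face, which sets C6 (O α) and C7 (Br β).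

Step 4
Reactants: 7 (1S,2R,3R,4S)-3,6-dibromocyclohex-5-ene-1,2,4-triol
Product: 8 (1R,2S,5S,6S)-3-bromo-7-oxabicyclo[4.1.0]hept-3-ene-2,5-diol (7α,8α-epoxide, C6-OH and C8a-OH α)
Conditions: NaOMe (1.1 equiv), THF–MeOH, 0 °C
Reagents that add atoms: none
Why: Halohydrin closure (intramolecular Williamson reaction), in which the more acidic C8 alkoxide of the vicinal diol, antiperiplanar to the β C7–Br bond in the triaxial half-chair, should displace bromide with inversion at C7 to give the α epoxide, which lies cis to both remaining hydroxyls so that no Payne migration can follow.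

Step 5
Reactants: 8 (1R,2S,5S,6S)-3-bromo-7-oxabicyclo[4.1.0]hept-3-ene-2,5-diol
Product: 9 (1R,2S,5S,6R)-3-bromo-5-[(tert-butyldimethylsilyl)oxy]-7-oxabicyclo[4.1.0]hept-3-en-2-ol (C6-OTBS, C8a-OH free)
Conditions: TBSCl (1.05 equiv), imidazole, CH2Cl2–DMF, −10 °C
Reagents that add atoms: tert-butyldimethylsilyl chloride, CC(C)(C)[Si](C)(C)Cl
Why: Selective monosilylation should take the C6 hydroxyl, because the C8a hydroxyl is crowded and deactivated by the neighbouring C–Br carbon; no stereocentre is touched.

Step 6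
Reactants: 9 (1R,2S,5S,6R)-3-bromo-5-[(tert-butyldimethylsilyl)oxy]-7-oxabicyclo[4.1.0]hept-3-en-2-ol
Product: 10 (1S,5S,6R)-3-bromo-5-[(tert-butyldimethylsilyl)oxy]-7-oxabicyclo[4.1.0]hept-3-en-2-one
Conditions: Dess–Martin periodinane (1.2 equiv), CH2Cl2, 0 °C to rt
Reagents that add atoms: none
Why: Dess–Martin oxidation of the remaining allylic alcohol should give the α-bromo epoxy enone under non-basic conditions that spare epoxide and silyl ether, the C8a stereocentre being deleted on purpose.

Step 7
Reactants: 10 (1S,5S,6R)-3-bromo-5-[(tert-butyldimethylsilyl)oxy]-7-oxabicyclo[4.1.0]hept-3-en-2-one; 11 1-(but-3-yn-1-yl)-4-methoxybenzene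
Product: 12 (1S,5S,6R)-5-[(tert-butyldimethylsilyl)oxy]-3-[5-(4-methoxyphenyl)pent-2-ynoyl]-7-oxabicyclo[4.1.0]hept-3-en-2-one
Conditions: PdCl2(PPh3)2 (5 mol %), CO (5 bar), Et3N (1.5 equiv), THF, 35 °C, no copper salt
Reagents that add atoms: carbon monoxide, [C-]#[O+]
Why: Carbonylative Sonogashira coupling, in which the electron-poor alkenyl bromide should add readily to Pd(0), CO pressure and the absence of copper favour acyl-palladium formation over direct alkynylation, and the epoxide (not allylic to any alkene here), the silyl ether and the three stereocentres stay untouched.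

Step 8
Reactants: 12 (1S,5S,6R)-5-[(tert-butyldimethylsilyl)oxy]-3-[5-(4-methoxyphenyl)pent-2-ynoyl]-7-oxabicyclo[4.1.0]hept-3-en-2-one; 5 6,7-dihydroxy-2-(2-phenylethyl)-4H-chromen-4-one
Product: 15 6-O-TBS ether of 16, via oxa-Michael enol 13 (not isolated), via epoxy-tetrahydrochromone 14 (not isolated)
Conditions: Cs2CO3 (0.3 equiv), 4 Å MS, MeCN–DMF 5:1, Ar, 0 °C; then dilution to 0.01 M, 45 °C
Reagents that add atoms: none
Why: Proposed new method: the substoichiometric carbonate should first ionise only the vinylogous-acid 7'-OH of 5 (para to C4'=O and clearly more acidic than 6'-OH), and this phenoxide should add to C5, the β-carbon of the doubly activated alkylidene-1,3-dicarbonyl of 12 and its most electrophilic site, to give 13. The C8a enolate oxygen then attacks the ynone terminus C2 (6-endo-dig oxa-Michael closure, favoured over 5-exo-dig in aprotic medium), which forms the 4-pyranone of 14 irreversibly, shuts the retro-Michael path and removes the acidity of H6. On warming, the base passes to 6'-OH, held over the β face by the pseudoaxial C5–O bond, and its phenoxide opens the epoxide at C7 in a 7-exo-tet SN2 closure of the dioxepine, attack at C8 being an 8-endo, 1,4-bridging mode that is out of reach. C5 is set by attack anti to the C6 silyl ether and the epoxide oxygen, which both shield the α face; C7 is inverted by backside attack while C6 and C8 keep their C–O bonds, so the all-cis oxygen triad of 12 becomes the all-trans array of 15. The closest known reaction types are the nucleophile-triggered annulation of 2-(1-alkynyl)-2-alken-1-ones to furans, the base-mediated closure of o-hydroxyaryl ynones to chromones and the intramolecular phenoxide opening of epoxides. The selectivities needed are O7' before O6', C5 before the ynone terminus, and intra- before intermolecular epoxide opening, secured in turn by the acidity order of the proton donors, by the double activation of C5 and by the dilution before heating.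

Step 9
Reactants: 15 6-O-TBS ether of 16
Product: 16 (+)-4'-methoxyaquisinenone G, (5R,6S,7R,8S)
Conditions: HF·pyridine, pyridine, THF, 0 °C to rt
Reagents that add atoms: none
Why: Fluoride-mediated silyl ether cleavage under buffered conditions should free the C6 hydroxyl and leave the two aryl alkyl ethers, both pyranones and all four stereocentres untouched.

Compound list
1 | 1-(2-hydroxy-4,5-dimethoxyphenyl)ethanone | CC(=O)c1cc(OC)c(OC)cc1O | starting material
2 | ethyl 3-phenylpropanoate | CCOC(=O)CCc1ccccc1 | starting material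
3 | 1-(2-hydroxy-4,5-dimethoxyphenyl)-5-phenylpentane-1,3-dione | COc1cc(O)c(cc1OC)C(=O)CC(=O)CCc1ccccc1 | intermediate
4 | 6,7-dimethoxy-2-(2-phenylethyl)-4H-chromen-4-one | COc1cc2oc(CCc3ccccc3)cc(=O)c2cc1OC | intermediate
5 | 6,7-dihydroxy-2-(2-phenylethyl)-4H-chromen-4-one | Oc1cc2oc(CCc3ccccc3)cc(=O)c2cc1O | intermediate
6 | (1S,2S)-3-bromocyclohexa-3,5-diene-1,2-diol | O[C@H]1C=CC=C(Br)[C@H]1O | starting material
7 | (1S,2R,3R,4S)-3,6-dibromocyclohex-5-ene-1,2,4-triol | O[C@@H]1C(Br)=C[C@H](O)[C@@H](Br)[C@@H]1O | intermediate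
8 | (1R,2S,5S,6S)-3-bromo-7-oxabicyclo[4.1.0]hept-3-ene-2,5-diol | O[C@@H]1C(Br)=C[C@H](O)[C@@H]2O[C@H]12 | intermediate
9 | (1R,2S,5S,6R)-3-bromo-5-[(tert-butyldimethylsilyl)oxy]-7-oxabicyclo[4.1.0]hept-3-en-2-ol | O[C@@H]1C(Br)=C[C@H](O[Si](C)(C)C(C)(C)C)[C@@H]2O[C@H]12 | intermediate
10 | (1S,5S,6R)-3-bromo-5-[(tert-butyldimethylsilyl)oxy]-7-oxabicyclo[4.1.0]hept-3-en-2-one | O=C1C(Br)=C[C@H](O[Si](C)(C)C(C)(C)C)[C@@H]2O[C@H]12 | intermediate
11 | 1-(but-3-yn-1-yl)-4-methoxybenzene | C#CCCc1ccc(OC)cc1 | starting material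
12 | (1S,5S,6R)-5-[(tert-butyldimethylsilyl)oxy]-3-[5-(4-methoxyphenyl)pent-2-ynoyl]-7-oxabicyclo[4.1.0]hept-3-en-2-one | O=C1C(C(=O)C#CCCc2ccc(OC)cc2)=C[C@H](O[Si](C)(C)C(C)(C)C)[C@@H]2O[C@H]12 | intermediate
13 | oxa-Michael adduct in its C8a enol form (5β-aryloxy through O7', 6α-OTBS, 7α,8α-epoxide, C4a alkynoyl) | COc1ccc(CCC#CC(=O)C2=C(O)[C@H]3O[C@H]3[C@@H](O[Si](C)(C)C(C)(C)C)[C@@H]2Oc4cc5oc(CCc6ccccc6)cc(=O)c5cc4O)cc1 | intermediate
14 | 5β-[(6-hydroxy-4-oxo-2-phenethyl-4H-chromen-7-yl)oxy]-6α-(TBS-oxy)-7α,8α-epoxy-2-[2-(4-methoxyphenyl)ethyl]-5,6,7,8-tetrahydrochromone | COc1ccc(CCc2cc(=O)c3c(o2)[C@H]4O[C@H]4[C@@H](O[Si](C)(C)C(C)(C)C)[C@@H]3Oc5cc6oc(CCc7ccccc7)cc(=O)c6cc5O)cc1 | intermediate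
15 | 6-O-TBS ether of 16 (5β-O7', 6α-OTBS, 7β-O6', 8α-OH) | COc1ccc(CCc2cc(=O)c3c(o2)[C@@H](O)[C@@H]2Oc4cc5c(=O)cc(CCc6ccccc6)oc5cc4O[C@H]3[C@@H]2O[Si](C)(C)C(C)(C)C)cc1 | intermediate
16 | (+)-4'-methoxyaquisinenone G, (5R,6S,7R,8S) | COc1ccc(CCc2cc(=O)c3c(o2)[C@@H](O)[C@@H]2Oc4cc5c(=O)cc(CCc6ccccc6)oc5cc4O[C@H]3[C@@H]2O)cc1 | target

Total step count: 9. Longest linear sequence: 7 (steps 3 to 9, from 6).

Steps most likely to fail

Step 8. Three processes may defeat the cascade.
- Vinylogous deprotonation at H6 of 12, followed by β-opening of the epoxide and aromatisation, may outrun the conjugate addition.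
- The less acidic but more nucleophilic O6' may add first and transpose the connectivity.
- Intermolecular opening at the allylic C8 may compete in the last stage.

The fallback sets out from 5 and 12 and comes back at 15. It separates the bond formations into reactions of known type, each run on its own.
- Catechol 5 is silylated twice (TBSCl, imidazole) to 6,7-bis(TBS-oxy)-2-phenethylchromone F1.
- The silyl ether of the more acidic phenol is cleaved selectively (cat. LiOAc, moist DMF) to 6-(TBS-oxy)-7-hydroxy-2-phenethylchromone F2. Any O-to-O silyl shift leaves the anion on O7'.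
- F2 is added to 12 with catalytic carbonate at 0 °C. This is oxa-Michael addition of a phenol to an alkylidene-1,3-dicarbonyl, followed by closure of the alkynyl 1,3-diketone to the 4-pyranone.
- The bis-silyl epoxy-tetrahydrochromone F3 is isolated.
- CsF in dilute DMF then removes only the aryl silyl ether, and the freed O6' phenoxide opens the epoxide to give 15.

Step 7. Direct alkynylation without CO insertion, or amine-induced decay of the very electrophilic product during the coupling, may erode 12. The fallback sets out from 9 and 11 and comes back at 12. It replaces palladium and CO by organolithium chemistry at the alcohol oxidation level.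
- Alkyne 11 is formylated (n-BuLi, then DMF) to 5-(4-methoxyphenyl)pent-2-ynal F4.
- Alcohol 9 is deprotonated with MeLi and subjected to bromine–lithium exchange with t-BuLi at −78 °C.
- The alkenyllithium is added to F4 to give the allylic propargylic diol F5 as a mixture of carbinol epimers.
- Double Dess–Martin oxidation of F5 gives 12 under non-basic conditions.

Step 4. Closure by the C6 alkoxide instead of the C8 alkoxide would give the regioisomeric 6,7-epoxide. The fallback sets out from 6 and comes back at 9. It makes the regiochemistry a matter of protecting groups.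
- Diol 6 is converted into the acetonide F6 (2,2-dimethoxypropane, cat. TsOH).
- NBS in aqueous THF gives the bromohydrin acetonide F7.
- The only free hydroxyl (C6) is silylated to the TBS ether F8.
- Aqueous acetic acid removes the acetonide to give the bromo diol F9.
- In F9, NaOMe can close the epoxide only from O8, which gives 9.

Further compounds
F1 | step 8 | 6,7-bis[(tert-butyldimethylsilyl)oxy]-2-(2-phenylethyl)-4H-chromen-4-one | CC(C)(C)[Si](C)(C)Oc1cc2oc(CCc3ccccc3)cc(=O)c2cc1O[Si](C)(C)C(C)(C)C
F2 | step 8 | 6-[(tert-butyldimethylsilyl)oxy]-7-hydroxy-2-(2-phenylethyl)-4H-chromen-4-one | Oc1cc2oc(CCc3ccccc3)cc(=O)c2cc1O[Si](C)(C)C(C)(C)C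
F3 | step 8 | 6'-O-TBS ether of 14 | COc1ccc(CCc2cc(=O)c3c(o2)[C@H]4O[C@H]4[C@@H](O[Si](C)(C)C(C)(C)C)[C@@H]3Oc5cc6oc(CCc7ccccc7)cc(=O)c6cc5O[Si](C)(C)C(C)(C)C)cc1
F4 | step 7 | 5-(4-methoxyphenyl)pent-2-ynal | O=CC#CCCc1ccc(OC)cc1
F5 | step 7 | 3-[1-hydroxy-5-(4-methoxyphenyl)pent-2-ynyl] analogue of 9 (carbinol epimers) | O[C@@H]1C(C(O)C#CCCc2ccc(OC)cc2)=C[C@H](O[Si](C)(C)C(C)(C)C)[C@@H]2O[C@H]12
F6 | step 4 | (3aS,7aS)-4-bromo-2,2-dimethyl-3a,7a-dihydro-1,3-benzodioxole | CC1(C)O[C@H]2C=CC=C(Br)[C@H]2O1
F7 | step 4 | C8,C8a-acetonide of 7 (C6-OH α, C7-Br β) | CC1(C)O[C@H]2[C@H](Br)[C@@H](O)C=C(Br)[C@H]2O1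
F8 | step 4 | C6-O-TBS ether of F7 | CC1(C)O[C@H]2[C@H](Br)[C@@H](O[Si](C)(C)C(C)(C)C)C=C(Br)[C@H]2O1
F9 | step 4 | C6-O-TBS ether of 7 | O[C@@H]1C(Br)=C[C@H](O[Si](C)(C)C(C)(C)C)[C@@H](Br)[C@@H]1O
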